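**Retrosynthetic overview**
1. The C7–O ester bond is made last by acylating the C7 allylic alcohol. The trans-5,7-diol comes from 5-OH-directed reduction of a C8=C9 enone, which is derived from a C7=C8 alkene by hydroboration, oxidation and dehydrogenation.
2. The strategy rests on the cyclopentane ring (C1–C2–C3–C4–C5): the tertiary hydroxyl on ring-fusion carbon C5 and the isopropyl group on C4 are cis-vicinal, which is the retron of a carbonyl-ene reaction. Cutting C4–C5 leads to a cycloheptenone (C5 ketone, C7=C8 alkene) that carries a 4-methylpent-3-enyl chain on C1.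
3. The C1 quaternary stereocentre comes from palladium-catalysed decarboxylative asymmetric allylation of an allyl enol carbonate; the allyl group is extended by hydroboration, oxidation and an isopropylidene Wittig reaction.
4. The seven-membered ring comes from 4-methylanisole by Birch reduction and chloro(methyl)carbene ring expansion.
5. Ring order: the cycloheptene is formed first (step 2), the cyclopentane second (step 8).

Key step: step 8

Numbering (daucane): C1 = quaternary ring-fusion carbon bearing CH3 (C15); C2, C3 = cyclopentane CH2; C4 bears the isopropyl group (C11–C13); C5 = carbinol ring-fusion carbon; C6 = CH2; C7 = ester carbon; C8 bears CH3 (C14); C9; C10. In the target the 5-OH, the 1-CH3 and the 4-isopropyl group are mutually cis on the cyclopentane and the C7 ester oxygen is trans to the 5-OH: (1R,4R,5S,7R). The descriptor of the quaternary carbon changes from S (9, 11, 12) to R (14) through CIP priorities only.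

Assumption: (S)-t-BuPHOX is taken to give the (S)-configured ketone 9, in the same sense as with simple 2-methylcycloalkanone enol carbonates; the (R)-ligand would be used if the sense were reversed.

**Route**

Step 1
Reactants: 1 4-methylanisole
Product: 2 1-methoxy-4-methylcyclohexa-1,4-diene
Conditions: Li, liquid NH3, THF, t-BuOH, −78 → −33 °C; then H2O
Reagents that add atoms: none
Why: Birch reduction of an anisole protonates the ring ortho and meta to the methoxy group, which should leave the enol ether and the methyl-substituted alkene as two isolated double bonds.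

Step 2
Reactants: 2 1-methoxy-4-methylcyclohexa-1,4-diene; 3 1,1-dichloroethane
Product: 5 2,5-dimethylcyclohepta-2,5-dien-1-one, via chlorocyclopropane adduct 4 (not isolated)
Conditions: n-BuLi, Et2O, −40 → 0 °C; then pyridine, 80 °C
Reagents that add atoms: 1,1-dichloroethane, CC(Cl)Cl
Why: The chloro(methyl)carbenoid formed by α-lithiation of 3 should cyclopropanate the more electron-rich enol ether alkene, and methoxy-assisted cyclopropyl-to-allyl cation opening of 4 with loss of chloride (halocarbene ring expansion of an enol ether) should give the 2-methyl enone once pyridine takes up the O-methyl group.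

Step 3
Reactants: 5 2,5-dimethylcyclohepta-2,5-dien-1-one; 6 allyl chloroformate
Product: 8 allyl 2,5-dimethylcyclohepta-1,5-dien-1-yl carbonate, via lithium enolate 7 (not isolated)
Conditions: LiBH(s-Bu)3, THF, −78 °C; then 6, −78 → 0 °C
Reagents that add atoms: allyl chloroformate, C=CCOC(=O)Cl
Why: Conjugate reduction of the α-methyl enone by the bulky trialkylborohydride at the unhindered β-CH should generate the tetrasubstituted enolate regiospecifically, and chloroformates acylate such hindered enolates on oxygen.

Step 4
Reactants: 8 allyl 2,5-dimethylcyclohepta-1,5-dien-1-yl carbonate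
Product: 9 (S)-2-allyl-2,5-dimethylcyclohept-5-en-1-one
Conditions: Pd2(dba)3 (2.5 mol %), (S)-t-BuPHOX (6 mol %), THF, 25 °C
Reagents that add atoms: none
Why: In this decarboxylative asymmetric allylic alkylation (Tsuji allylation with a PHOX ligand), oxidative addition to zerovalent palladium and loss of CO2 give a chiral allylpalladium enolate whose inner-sphere C–C coupling should set the quaternary centre as (S) under ligand control without enolate equilibration.

Step 5
Reactants: 9 (S)-2-allyl-2,5-dimethylcyclohept-5-en-1-one
Product: 11 (S)-2-(3-hydroxypropyl)-2,5-dimethylcyclohept-5-en-1-one, via B-alkyl-9-BBN adduct 10 (not isolated)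
Conditions: 9-BBN, THF, 0 → 25 °C; then H2O2, aq. NaOAc, 0 °C
Reagents that add atoms: hydrogen peroxide, OO
Why: Anti-Markovnikov hydroboration with 9-BBN is far faster at the monosubstituted alkene than at the trisubstituted ring alkene or the α-quaternary ketone, and buffered peroxide oxidation of the C–B bond avoids base-induced conjugation of the β,γ-enone.

Step 6
Reactants: 11 (S)-2-(3-hydroxypropyl)-2,5-dimethylcyclohept-5-en-1-one
Product: 12 3-[(1S)-1,5-dimethyl-2-oxocyclohept-4-en-1-yl]propanal
Conditions: DMP, CH2Cl2, 0 → 25 °C
Reagents that add atoms: none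
Why: Dess–Martin oxidation converts the primary alcohol into the aldehyde under neutral conditions that leave the β,γ-unsaturated ketone and the quaternary centre untouched.

Step 7
Reactants: 12 3-[(1S)-1,5-dimethyl-2-oxocyclohept-4-en-1-yl]propanal; 13 isopropyltriphenylphosphonium iodide
Product: 14 (R)-2,5-dimethyl-2-(4-methylpent-3-en-1-yl)cyclohept-5-en-1-one
Conditions: 13, n-BuLi, THF, 0 °C; then 12, −78 → 25 °C
Reagents that add atoms: isopropyltriphenylphosphonium iodide, CC(C)[P+](c1ccccc1)(c1ccccc1)c1ccccc1.[I-]
Why: Wittig olefination with the non-stabilised isopropylidene ylide is much faster at the aldehyde than at the neopentyl α-quaternary ketone, so only the side chain should be olefinated.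

Step 8
Reactants: 14 (R)-2,5-dimethyl-2-(4-methylpent-3-en-1-yl)cyclohept-5-en-1-one
Product: 16 (1R,4R,5S)-dauca-7,11-dien-5-ol, via aluminium alkoxide 15 (not isolated)
Conditions: Me2AlCl (1.5 equiv), CH2Cl2, −78 → −20 °C; then H2O
Reagents that add atoms: none
Why: Me2AlCl complexes the C5 ketone, the nucleophilic C4 terminus of the 2-methylprop-1-enyl unit bonds to C5 while a hydrogen of an allylic methyl passes to oxygen through a six-membered transition state, and the alcohol–aluminium complex loses methane to alkoxide 15 so that no free proton acid builds up. The closest known reaction type is the Lewis-acid-promoted intramolecular carbonyl-ene cyclisation of δ,ε-unsaturated aldehydes and ketones to 2-isopropenylcyclopentanols, with the tether on the olefinic terminus of the ene unit. The cyclopentane (C1–C2–C3–C4–C5) closes in a 5-exo-trig mode at the carbonyl carbon, the isopropylidene π bond also lying outside the new ring. C5 is set by the three-carbon tether, which can reach only the carbonyl face on its own side of the seven-membered ring, so the hydroxyl ends cis to the C1 methyl in a cis-fused bicycle; C4 is set by the cyclic hydrogen transfer, which needs oxygen and the isopropylidene carbon syn across the new bond and so places isopropenyl cis to the hydroxyl, giving (4R,5S) from (1R). The step needs chemoselectivity for the side-chain alkene over the ring alkene and over enolisation of the β,γ-unsaturated ketone: the trisubstituted side-chain alkene is the only π bond that can reach C5 through an unstrained ring, and the low temperature and the proton-scavenging aluminium reagent are meant to suppress double-bond migration and chloride capture.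

Step 9
Reactants: 16 (1R,4R,5S)-dauca-7,11-dien-5-ol
Product: 17 (1R,4R,5S)-dauc-7-en-5-ol
Conditions: H2 (1 atm), RhCl(PPh3)3 (5 mol %), toluene–EtOH, 25 °C
Reagents that add atoms: none
Why: Homogeneous hydrogenation with RhCl(PPh3)3 discriminates by alkene substitution, so the 1,1-disubstituted isopropenyl group should be saturated while the trisubstituted ring alkene is retained; no stereocentre is formed.

Step 10
Reactants: 17 (1R,4R,5S)-dauc-7-en-5-ol
Product: 19 daucane-5,7-diol (C1, C4, C5 as in 17; epimers at C7 and C8), via C7 alkylborane 18 (not isolated)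
Conditions: BH3·THF, THF, 0 → 25 °C; then NaOH, H2O2, 0 → 25 °C
Reagents that add atoms: hydrogen peroxide, OO
Why: Hydroboration–oxidation places boron and then oxygen on the less substituted alkene carbon C7; the configurations created at C7 and C8 are of no consequence because both centres are re-made in steps 11 to 13.

Step 11
Reactants: 19 daucane-5,7-diol
Product: 20 5-hydroxydaucan-7-one (C1, C4, C5 as in 17; epimers at C8)
Conditions: DMP, CH2Cl2, 0 → 25 °C
Reagents that add atoms: none
Why: Dess–Martin oxidation takes the secondary C7 alcohol to the ketone, the tertiary C5 alcohol cannot be oxidised, and the neutral conditions should spare the β-hydroxy ketone from retro-aldol cleavage.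

Step 12
Reactants: 20 5-hydroxydaucan-7-one
Product: 21 (1R,4R,5S)-5-hydroxydauc-8-en-7-one
Conditions: IBX, 4-methoxypyridine N-oxide, DMSO, 25 °C
Reagents that add atoms: none
Why: IBX dehydrogenation of a ketone through its enol can only proceed toward C8, because C5 carries no hydrogen, and loss of a C9 hydrogen should give the conjugated endocyclic trisubstituted enone.

Step 13
Reactants: 21 (1R,4R,5S)-5-hydroxydauc-8-en-7-one
Product: 22 (1R,4R,5S,7R)-dauc-8-ene-5,7-diol
Conditions: Me4NBH(OAc)3, MeCN–AcOH (1:1), −20 °C
Reagents that add atoms: none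
Why: In this Evans–Saksena reduction the C5 hydroxyl exchanges onto boron and delivers hydride intramolecularly to the face of the C7 carbonyl on its own side, which should give the anti (trans) 5,7-diol, that is (7R), by 1,2-reduction only.

Step 14
Reactants: 22 (1R,4R,5S,7R)-dauc-8-ene-5,7-diol; 23 3,4-dimethoxybenzoyl chloride
Product: 24 (1R,4R,5S,7R)-5-hydroxydauc-8-en-7-yl 3,4-dimethoxybenzoate
Conditions: 23, Et3N, DMAP (cat.), CH2Cl2, 0 → 25 °C
Reagents that add atoms: 3,4-dimethoxybenzoyl chloride, COc1ccc(C(=O)Cl)cc1OC
Why: DMAP-catalysed acylation should esterify the secondary allylic C7 alcohol with retention of configuration and leave the hindered tertiary C5 alcohol free.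

**Compound list**
1 | 4-methylanisole | COc1ccc(C)cc1 | starting material
2 | 1-methoxy-4-methylcyclohexa-1,4-diene | COC1=CCC(C)=CC1 | intermediate
3 | 1,1-dichloroethane | CC(Cl)Cl | starting material
4 | 7-chloro-1-methoxy-4,7-dimethylbicyclo[4.1.0]hept-3-ene (racemic, C7 epimers) | COC12CC=C(C)CC1C2(C)Cl | intermediate
5 | 2,5-dimethylcyclohepta-2,5-dien-1-one | O=C1CC=C(C)CC=C1C | intermediate
6 | allyl chloroformate | C=CCOC(=O)Cl | starting material
7 | lithium 2,5-dimethylcyclohepta-1,5-dien-1-olate | [Li+].[O-]C1=C(C)CCC(C)=CC1 | intermediate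
8 | allyl 2,5-dimethylcyclohepta-1,5-dien-1-yl carbonate | C=CCOC(=O)OC1=C(C)CCC(C)=CC1 | intermediate
9 | (S)-2-allyl-2,5-dimethylcyclohept-5-en-1-one | C=CC[C@]1(C)CCC(C)=CCC1=O | intermediate
10 | 9-[3-(1,5-dimethyl-2-oxocyclohept-4-en-1-yl)propyl]-9-borabicyclo[3.3.1]nonane, quaternary centre as in 9 | B1(CCC[C@]2(C)CCC(C)=CCC2=O)C3CCCC1CCC3 | intermediate
11 | (S)-2-(3-hydroxypropyl)-2,5-dimethylcyclohept-5-en-1-one | OCCC[C@]1(C)CCC(C)=CCC1=O | intermediate
12 | 3-[(1S)-1,5-dimethyl-2-oxocyclohept-4-en-1-yl]propanal | O=CCC[C@]1(C)CCC(C)=CCC1=O | intermediate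
13 | isopropyltriphenylphosphonium iodide | CC(C)[P+](c1ccccc1)(c1ccccc1)c1ccccc1.[I-] | starting material
14 | (R)-2,5-dimethyl-2-(4-methylpent-3-en-1-yl)cyclohept-5-en-1-one | CC(C)=CCC[C@]1(C)CCC(C)=CCC1=O | intermediate
15 | chloro(methyl)aluminium 5-alkoxide of 16 | C=C(C)[C@H]1CC[C@]2(C)CCC(C)=CC[C@]12O[Al](C)Cl | intermediate
16 | (1R,4R,5S)-dauca-7,11-dien-5-ol (cis-fused; 5-OH cis to 1-CH3 and to 4-isopropenyl) | C=C(C)[C@H]1CC[C@]2(C)CCC(C)=CC[C@]12O | intermediate
17 | (1R,4R,5S)-dauc-7-en-5-ol | CC(C)[C@H]1CC[C@]2(C)CCC(C)=CC[C@]12O | intermediate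
18 | 7-boranyldaucan-5-ol (C1, C4, C5 as in 17; drawn as the monoalkylborane; C7 and C8 epimers) | CC(C)[C@H]1CC[C@]2(C)CCC(C)C(B)C[C@]12O | intermediate
19 | daucane-5,7-diol (C1, C4, C5 as in 17; C7 and C8 epimers) | CC(C)[C@H]1CC[C@]2(C)CCC(C)C(O)C[C@]12O | intermediate
20 | 5-hydroxydaucan-7-one (C1, C4, C5 as in 17; C8 epimers) | CC(C)[C@H]1CC[C@]2(C)CCC(C)C(=O)C[C@]12O | intermediate
21 | (1R,4R,5S)-5-hydroxydauc-8-en-7-one | CC(C)[C@H]1CC[C@]2(C)CC=C(C)C(=O)C[C@]12O | intermediate
22 | (1R,4R,5S,7R)-dauc-8-ene-5,7-diol (7-OH trans to 5-OH) | CC(C)[C@H]1CC[C@]2(C)CC=C(C)[C@H](O)C[C@]12O | intermediate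
23 | 3,4-dimethoxybenzoyl chloride | COc1ccc(C(=O)Cl)cc1OC | starting material
24 | (1R,4R,5S,7R)-5-hydroxydauc-8-en-7-yl 3,4-dimethoxybenzoate (CNP0196585.1) | COc1ccc(C(=O)O[C@@H]2C[C@]3(O)[C@@H](C(C)C)CC[C@]3(C)CC=C2C)cc1OC | target

**Step count**
Total steps: 14. Longest linear sequence: 14 steps (from 1).

**Steps most likely to fail**

1. Step 8. The Lewis acid may move the ring double bond into conjugation with the ketone, the cyclisation may turn stepwise with chloride capture or proton loss to alkene isomers, or the cis relation at C4 may erode. The fallback sets out from 12 and returns at 16. Aldehyde 12 would be olefinated with the β-silyl ylide Ph3P=C(CH3)CH2SiMe3 (from ethyltriphenylphosphonium bromide, n-BuLi and (iodomethyl)trimethylsilane, then a second equivalent of n-BuLi) to give the allylsilane (R)-2,5-dimethyl-2-[4-methyl-5-(trimethylsilyl)pent-3-en-1-yl]cyclohept-5-en-1-one F1 as an E/Z mixture. An intramolecular Hosomi–Sakurai addition (TiCl4, CH2Cl2, −78 °C) would then form the same C4–C5 bond with allylic transposition, which unveils the isopropenyl group and gives 16. The ring-fusion sense is fixed by the tether as before; the C4 configuration would depend on the trigger, and a fluoride trigger is the second option.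

2. Step 12. The β-hydroxy ketone may lose the C5 hydroxyl by β-elimination or open by retro-aldol cleavage under the oxidation conditions, or hydrogen may be lost from the C14 methyl to give an exocyclic alkene. The fallback sets out from 20 and returns at 21. Thermodynamic silylation (Me3SiCl, NaI, Et3N, MeCN) would give 5-(trimethylsilyloxy)-7-(trimethylsilyloxy)dauc-7-ene F2, which masks the tertiary alcohol and fixes the enol on the C8 side. Saegusa–Ito oxidation with Pd(OAc)2 (divalent palladium) in MeCN would give 5-(trimethylsilyloxy)dauc-8-en-7-one F3, and HF·pyridine in THF would release 21.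

3. Step 3. Hydride may add 1,2 instead of 1,4 to the cycloheptadienone, or proton transfer may scramble the dienolate before trapping. The fallback sets out from 5 and returns at 9, bypassing 7 and 8. Conjugate reduction with [(Ph3P)CuH]6 in the presence of Me3SiCl would give 2,5-dimethyl-1-(trimethylsilyloxy)cyclohepta-1,5-diene F4 under non-basic conditions. The enol-silane variant of the asymmetric allylation (Pd2(dba)3, (S)-t-BuPHOX, diallyl carbonate, Bu4N[Ph3SiF2], THF, 25 °C) would then give 9.

**Further compounds**
F1 | step 8 | (R)-2,5-dimethyl-2-[4-methyl-5-(trimethylsilyl)pent-3-en-1-yl]cyclohept-5-en-1-one (E/Z mixture) | C[Si](C)(C)CC(C)=CCC[C@]1(C)CCC(C)=CCC1=O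
F2 | step 12 | 5-(trimethylsilyloxy)-7-(trimethylsilyloxy)dauc-7-ene | CC(C)[C@H]1CC[C@]2(C)CCC(C)=C(O[Si](C)(C)C)C[C@]12O[Si](C)(C)C
F3 | step 12 | 5-(trimethylsilyloxy)dauc-8-en-7-one | CC(C)[C@H]1CC[C@]2(C)CC=C(C)C(=O)C[C@]12O[Si](C)(C)C
F4 | step 3 | 2,5-dimethyl-1-(trimethylsilyloxy)cyclohepta-1,5-diene | C[Si](C)(C)OC1=C(C)CCC(C)=CC1
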